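**Assumption:** 2,3‑O‑isopropylidene‑α‑L‑sorbofuranose (the mono‑acetonide of L‑sorbose) is bought as such; the target is the (1S,2S,3R,6R) isomer drawn in the SMILES (pipoxide skeleton).

**Retrosynthetic overview**
1. The vinyl epoxide comes from 1,4‑endoperoxide 10 by phosphite deoxygenation; 10 comes from a [4+2] cycloaddition of singlet oxygen to dienol 9, syn to its free OH. This step sets both epoxide stereocentres.
2. Dienol 9 comes from dehydration of the tertiary carbinol of cyclohexene 6, with the secondary OH masked as a TES ether for that step.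
3. Cyclohexene 6 comes from ring‑closing metathesis of 1,7‑diene 5. Ring order: carbocycle, then dioxabicycle, then oxirane.
4. Diene 5 comes from zinc fragmentation/allylation of 6‑iodo‑sorbofuranose 3. Sorbose C‑3/C‑4 become the trans‑diol carbons; the O‑1/O‑4 benzoates and acetonide‑masked O‑3 already match the target's ester pattern.
5. 3 comes from commercial L‑sorbose mono‑acetonide 1.

**Route**

Step 1
Reactants: 1 2,3‑O‑isopropylidene‑α‑L‑sorbofuranose
Product: 2 6‑deoxy‑6‑iodo‑2,3‑O‑isopropylidene‑α‑L‑sorbofuranose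
Conditions: PPh3, I2, imidazole, THF, 0 °C → rt
Reagents that add atoms: iodine, II
Why: Garegg–Samuelsson (Appel‑type) iodination proceeds by SN2 only at the unhindered primary C‑6, because the C‑1 carbinol is neopentyl (next to the ketal carbon) and C‑4 is secondary; no stereocentre is touched.

Step 2
Reactants: 2 6‑deoxy‑6‑iodo‑2,3‑O‑isopropylidene‑α‑L‑sorbofuranose
Product: 3 1,4‑di‑O‑benzoyl‑6‑deoxy‑6‑iodo‑2,3‑O‑isopropylidene‑α‑L‑sorbofuranose
Conditions: BzCl, pyridine, DMAP (cat.), CH2Cl2, 0 °C → rt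
Reagents that add atoms: benzoyl chloride, O=C(Cl)c1ccccc1
Why: DMAP‑catalysed acylation installs both benzoates of the target on O‑1 and O‑4 while O‑3, the future free hydroxyl, stays locked in the acetonide.

Step 3
Reactants: 3 1,4‑di‑O‑benzoyl‑6‑deoxy‑6‑iodo‑2,3‑O‑isopropylidene‑α‑L‑sorbofuranose
Product: 5 (3S,4R)-2‑allyl‑2,3‑dihydroxyhex‑5‑ene‑1,4‑diyl dibenzoate (C‑2 epimers), via hydroxy ketone 4 (not isolated)
Conditions: Zn dust (activated), allyl bromide, THF/H2O 4:1, sonication, 40 °C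
Reagents that add atoms: allyl bromide, C=CCBr
Why: Bernet–Vasella reductive fragmentation (Zn insertion into C–I, β‑elimination of the ring oxygen, collapse of the hemiketal with loss of acetone) unmasks vinyl group, ketone and free 3‑OH at once, and the ketone is trapped in situ by ester‑tolerant Barbier allylation; the new carbinol centre is uncontrolled but is destroyed in step 6, and C‑3/C‑4 are untouched.

Step 4
Reactants: 5 (3S,4R)-2‑allyl‑2,3‑dihydroxyhex‑5‑ene‑1,4‑diyl dibenzoate (C‑2 epimers)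
Product: 6 [(5R,6S)-5‑(benzoyloxy)-1,6‑dihydroxycyclohex‑3‑en‑1‑yl]methyl benzoate (C‑1 epimers)
Conditions: Grubbs II (5 mol %), CH2Cl2 (0.01 M), 40 °C
Reagents that add atoms: none
Why: Ring‑closing olefin metathesis of the 1,7‑diene gives the cyclohexene with loss of ethylene; free hydroxyls and the allylic benzoate are tolerated and no stereocentre is involved.

Step 5
Reactants: 6 [(5R,6S)-5‑(benzoyloxy)-1,6‑dihydroxycyclohex‑3‑en‑1‑yl]methyl benzoate (C‑1 epimers)
Product: 7 [(5R,6S)-5‑(benzoyloxy)-1‑hydroxy‑6‑(triethylsilyloxy)cyclohex‑3‑en‑1‑yl]methyl benzoate (C‑1 epimers)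
Conditions: TESCl, imidazole, DMF, 0 °C
Reagents that add atoms: chlorotriethylsilane, CC[Si](Cl)(CC)CC
Why: Silylation is selective for the secondary over the tertiary hydroxyl, so that only the tertiary alcohol is exposed to the dehydrating agent in the next step.

Step 6
Reactants: 7 [(5R,6S)-5‑(benzoyloxy)-1‑hydroxy‑6‑(triethylsilyloxy)cyclohex‑3‑en‑1‑yl]methyl benzoate (C‑1 epimers)
Product: 8 [(5R,6R)-5‑(benzoyloxy)-6‑(triethylsilyloxy)cyclohexa‑1,3‑dien‑1‑yl]methyl benzoate
Conditions: Burgess reagent, benzene, 50 °C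
Reagents that add atoms: none
Why: Burgess dehydration (syn Ei elimination of the tertiary sulfamate ester) should remove the most acidic, allylic cis‑hydrogen at C‑2 to give the conjugated 1,3‑diene; both carbinol epimers converge and C‑5/C‑6 are untouched.

Step 7
Reactants: 8 [(5R,6R)-5‑(benzoyloxy)-6‑(triethylsilyloxy)cyclohexa‑1,3‑dien‑1‑yl]methyl benzoate
Product: 9 [(5R,6R)-5‑(benzoyloxy)-6‑hydroxycyclohexa‑1,3‑dien‑1‑yl]methyl benzoate
Conditions: HF·pyridine, pyridine, THF, 0 °C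
Reagents that add atoms: none
Why: Buffered fluoride cleavage of the Si–O bond frees the directing hydroxyl without touching the benzoates or acidifying the aromatisation‑prone dienol.

Step 8
Reactants: 9 [(5R,6R)-5‑(benzoyloxy)-6‑hydroxycyclohexa‑1,3‑dien‑1‑yl]methyl benzoate
Product: 11 [(1S,2S,3R,6R)-3‑(benzoyloxy)-2‑hydroxy‑7‑oxabicyclo[4.1.0]hept‑4‑en‑1‑yl]methyl benzoate (target), via endoperoxide 10 (not isolated)
Conditions: O2, tetraphenylporphyrin (cat.), hν (visible), CH2Cl2, −20 °C; Ar purge; then P(OMe)3, −20 °C → rt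
Reagents that add atoms: dioxygen, O=O
Why: Suprafacial [4+2] cycloaddition of singlet oxygen across C‑1/C‑4 of the s‑cis diene is expected on the face syn to the hydrogen‑bonding 6‑OH and anti to the 5‑benzoate, which sets both new C–O centres; trimethyl phosphite then attacks the less hindered peroxide oxygen (on the secondary carbon) and the tertiary alkoxide closes the oxirane by SN2′ on the same face (deoxygenation of a 1,4‑endoperoxide to a vinyl epoxide).

**Compound list**
1 | 2,3‑O‑isopropylidene‑α‑L‑sorbofuranose | OC[C@]12OC(C)(C)O[C@H]1[C@H](O)[C@H](CO)O2 | starting material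
2 | 6‑deoxy‑6‑iodo‑2,3‑O‑isopropylidene‑α‑L‑sorbofuranose | OC[C@]12OC(C)(C)O[C@H]1[C@H](O)[C@H](CI)O2 | intermediate
3 | 1,4‑di‑O‑benzoyl‑6‑deoxy‑6‑iodo‑2,3‑O‑isopropylidene‑α‑L‑sorbofuranose | O=C(OC[C@]12OC(C)(C)O[C@H]1[C@H](OC(=O)c3ccccc3)[C@H](CI)O2)c4ccccc4 | intermediate
4 | (3S,4R)-3‑hydroxy‑2‑oxohex‑5‑ene‑1,4‑diyl dibenzoate (hydroxy ketone, formed in the flask) | O=C(OCC(=O)[C@@H](O)[C@H](OC(=O)c1ccccc1)C=C)c1ccccc1 | intermediate
5 | (3S,4R)-2‑allyl‑2,3‑dihydroxyhex‑5‑ene‑1,4‑diyl dibenzoate (C‑2 epimers) | O=C(OCC(O)(CC=C)[C@@H](O)[C@H](OC(=O)c1ccccc1)C=C)c1ccccc1 | intermediate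
6 | [(5R,6S)-5‑(benzoyloxy)-1,6‑dihydroxycyclohex‑3‑en‑1‑yl]methyl benzoate (C‑1 epimers) | O=C(OCC1(O)CC=C[C@@H](OC(=O)c2ccccc2)[C@@H]1O)c1ccccc1 | intermediate
7 | [(5R,6S)-5‑(benzoyloxy)-1‑hydroxy‑6‑(triethylsilyloxy)cyclohex‑3‑en‑1‑yl]methyl benzoate (C‑1 epimers) | O=C(OCC1(O)CC=C[C@@H](OC(=O)c2ccccc2)[C@@H]1O[Si](CC)(CC)CC)c1ccccc1 | intermediate
8 | [(5R,6R)-5‑(benzoyloxy)-6‑(triethylsilyloxy)cyclohexa‑1,3‑dien‑1‑yl]methyl benzoate | O=C(OCC1=CC=C[C@@H](OC(=O)c2ccccc2)[C@@H]1O[Si](CC)(CC)CC)c1ccccc1 | intermediate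
9 | [(5R,6R)-5‑(benzoyloxy)-6‑hydroxycyclohexa‑1,3‑dien‑1‑yl]methyl benzoate | O=C(OCC1=CC=C[C@@H](OC(=O)c2ccccc2)[C@@H]1O)c1ccccc1 | intermediate
10 | [(1S,4S,7S,8S)-8‑(benzoyloxy)-7‑hydroxy‑2,3‑dioxabicyclo[2.2.2]oct‑5‑en‑1‑yl]methyl benzoate (peroxide bridge syn to 7‑OH, anti to 8‑OBz; formed in the flask) | O=C(OC[C@@]12OO[C@@H](C=C1)[C@@H](OC(=O)c3ccccc3)[C@@H]2O)c4ccccc4 | intermediate
11 | [(1S,2S,3R,6R)-3‑(benzoyloxy)-2‑hydroxy‑7‑oxabicyclo[4.1.0]hept‑4‑en‑1‑yl]methyl benzoate | O=C(OC[C@@]12O[C@@H]1C=C[C@@H](OC(=O)c1ccccc1)[C@@H]2O)c1ccccc1 | target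

**Totals**
Total step count: 8. Longest linear sequence: 8 (fully linear from 1).

**Three steps most likely to fail, with fallbacks**

Step 3. Hydroxy ketone 4 carries an α‑benzoyloxy group that zinc could cleave reductively, a β‑benzoate that can eliminate, and a free hydroxyl next to a benzoate that invites acyl migration. Fallback: set out from 2 and keep all esters out of the metal step. Zinc (or indium) fragmentation/allylation of the unprotected iodo diol 2 in THF/H2O gives the tetraol (5S,6R)-4‑(hydroxymethyl)octa‑1,7‑diene‑4,5,6‑triol F1. Ring‑closing metathesis (Hoveyda–Grubbs II, CH2Cl2/MeOH) gives (5R,6S)-1‑(hydroxymethyl)cyclohex‑3‑ene‑1,5,6‑triol F2. The two benzoates are then put on late by regioselective acylation (BzCl 2.1 equiv, pyridine, −40 °C): the primary and the less hindered allylic 5‑OH should react before the 6‑OH, which is flanked by the quaternary carbon, and before the tertiary OH. The sequence rejoins the route at 6.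

Step 6. Elimination could go toward C‑6 or the CH2OBz carbon instead of C‑2, and the diene can aromatise by loss of benzoic acid. Fallback: set out from 3 and fix the position of the new double bond with silicon. The same zinc fragmentation, but with Barbier addition of (E)-(3‑bromoprop‑1‑en‑1‑yl)trimethylsilane (C[Si](C)(C)/C=C/CBr; Zn or CrCl2), gives the β‑hydroxysilane (3S,4R)-2,3‑dihydroxy‑2‑[1‑(trimethylsilyl)prop‑2‑en‑1‑yl]hex‑5‑ene‑1,4‑diyl dibenzoate F3. Ring‑closing metathesis gives [(5R,6S)-5‑(benzoyloxy)-1,6‑dihydroxy‑2‑(trimethylsilyl)cyclohex‑3‑en‑1‑yl]methyl benzoate F4. A mild acid‑promoted Peterson elimination (BF3·OEt2 or PPTS, CH2Cl2, −40 °C) can only form the C‑1/C‑2 double bond and needs no hydroxyl protection. It rejoins the route at 9, bypassing 5–8.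

Step 8. The hydroxyl‑directed facial selectivity of the singlet‑oxygen addition may be modest, the phosphite may attack the other peroxide oxygen, and dienol 9 or endoperoxide 10 may decompose. Fallback: set out from 9 and deliver the oxirane oxygen directly by hydroxyl‑directed epoxidation (VO(acac)2, t‑BuOOH, CH2Cl2, 0 °C). This epoxidises only the allylic‑alcohol double bond, syn to the 6‑OH, and arrives at 11. No new compound arises on this path: none F0.

**Further compounds**
F1 | step 3 | (5S,6R)-4‑(hydroxymethyl)octa‑1,7‑diene‑4,5,6‑triol (C‑4 epimers) | OCC(O)(CC=C)[C@@H](O)[C@H](O)C=C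
F2 | step 3 | (5R,6S)-1‑(hydroxymethyl)cyclohex‑3‑ene‑1,5,6‑triol (C‑1 epimers) | OCC1(O)CC=C[C@@H](O)[C@@H]1O
F3 | step 6 | (3S,4R)-2,3‑dihydroxy‑2‑[1‑(trimethylsilyl)prop‑2‑en‑1‑yl]hex‑5‑ene‑1,4‑diyl dibenzoate (diastereomer mixture) | O=C(OCC(O)(C(C=C)[Si](C)(C)C)[C@@H](O)[C@H](OC(=O)c1ccccc1)C=C)c1ccccc1
F4 | step 6 | [(5R,6S)-5‑(benzoyloxy)-1,6‑dihydroxy‑2‑(trimethylsilyl)cyclohex‑3‑en‑1‑yl]methyl benzoate (diastereomer mixture) | O=C(OCC1(O)C([Si](C)(C)C)C=C[C@@H](OC(=O)c2ccccc2)[C@@H]1O)c1ccccc1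
F0 | step 8 | none | none
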